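**Strategy**

Ring A (tetrahydrofuran O1, C2–C5) is disconnected at O1–C2: C2 is benzylic and para to the oxygen of ring B, a latent p-quinone methide carbon. A 5-menthyloxybutyrolactone from a three-component conjugate addition–aldol reaction carries C3 and C4; in one flask LiAlH4 turns its carbonyl and acetal carbons into two CH2OH groups and frees the ring B phenol, then acid dehydrates the 4-hydroxybenzylic carbinol to the quinone methide, which the C5 hydroxyl captures 5-exo. The lactone oxygen becomes O1 and C2 is set trans to C3. Evans aldol and Mitsunobu inversion add the erythro glyceryl aryl ether; late ketone unmasking and C4 epimerisation give the all-trans ring.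

Key step: step 4

**Remarks**

- Locants: ring A = O1, C2 (bears ring B), C3 (CH2OH), C4 (aroyl of ring C), C5. Ring D is the guaiacyl ring. The side chain on the para-oxygen of ring B is C-α (carbinol on ring D), C-β (aryloxy carbon), C-γ (CH2OH).
- Assumption: compounds 1, 3, 5, 12 and 16 are taken as commercial; 5 is otherwise two steps from furfural and l-menthol.
- Assumption: the carbinol carbon made in step 3 forms as an epimer mixture and is drawn without configuration in 8 and 9; step 4 erases it.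

**Route**

Step 1
Reactants: 1 4-(benzyloxy)-3,5-dimethoxybenzaldehyde
Product: 2 2-[4-(benzyloxy)-3,5-dimethoxyphenyl]-1,3-dithiane
Conditions: HS(CH2)3SH, BF3·OEt2 (cat.), CH2Cl2, 0 → 23 °C
Reagents that add atoms: propane-1,3-dithiol, SCCCS
Why: Lewis-acid-catalysed thioacetalisation should give the Corey–Seebach acyl anion equivalent whose dithiane carbon becomes the aroyl carbon on C4; no stereocentre is formed.

Step 2
Reactants: 3 syringaldehyde
Product: 4 4-formyl-2,6-dimethoxyphenyl pivalate
Conditions: PivCl, Et3N, DMAP (cat.), CH2Cl2, 0 → 23 °C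
Reagents that add atoms: pivaloyl chloride, CC(C)(C)C(Cl)=O
Why: DMAP-catalysed O-acylation; the hindered ester masks the ring B phenol through the enolate chemistry, keeps the benzylic carbinol of 8 from ionising, and is cleaved by LiAlH4 in step 4.

Step 3
Reactants: 2 aryl dithiane; 5 (5R)-5-(l-menthyloxy)furan-2(5H)-one; 4 aldehyde
Product: 8 lactone aldol adduct (3S,4R,5R; carbinol epimers), via lithiodithiane 6 (not isolated), via lithium enolate 7 (not isolated)
Conditions: n-BuLi, THF, −78 → −30 °C; 5, −78 °C; 4, −78 °C; AcOH, −78 °C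
Reagents that add atoms: none
Why: Tandem conjugate addition–aldol reaction on a chiral 5-alkoxybutenolide: 6 should add 1,4 anti to the menthyloxy group (sets C4) and enolate 7 should take the aldehyde anti to the new C4 substituent (sets C3, trans,trans lactone).

Step 4
Reactants: 8 lactone aldol adduct
Product: 11 phenolic tetrahydrofuran (2S,3R,4R), via phenolic triol 9 (not isolated), via quinone methide 10 (not isolated)
Conditions: LiAlH4, THF, 0 → 23 °C; then EtOAc, 1 M aq. HCl to pH 2, 23–40 °C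
Reagents that add atoms: none
Why: LiAlH4 reduces the lactone carbonyl to CH2OH, reduces the aldehyde released when the menthyl hemiacetal collapses (the former ring oxygen stays on that carbon, the future C5–O1) and cleaves the pivalate, giving phenolic triol 9; on acidification the 4-hydroxy-3,5-dimethoxybenzylic carbinol loses water to p-quinone methide 10 and the C5 hydroxyl adds to the methide carbon (oxa-1,6-addition), re-aromatising ring B and forming O1–C2. The closest known reaction type is the biomimetic quinone methide cycloetherification (acid-catalysed cyclodehydration) of benzylic 1,4-diols in lignan chemistry. Ring A closes 5-exo-trig, whereas the other hydroxymethyl could only form an oxetane. The new stereocentre C2 is controlled by C3: the aryl group should end trans to the C3 hydroxymethyl, and because addition to the quinone methide is reversible this is the thermodynamic isomer, so both carbinol epimers of 8 converge. The step needs O- over C-capture (Friedel–Crafts attack by ring C on the benzylic electrophile); dilute acid keeps the electrophile as the neutral quinone methide, which the hydroxyl four atoms away should trap far faster than an arene can. C3 and C4 are not touched, since after the reduction neither is next to a carbonyl group.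

Step 5
Reactants: 12 (R)-4-benzyl-1,3-oxazolidin-2-one
Product: 14 (R)-4-benzyl-3-(bromoacetyl)-1,3-oxazolidin-2-one, via N-lithio oxazolidinone 13 (not isolated)
Conditions: n-BuLi, THF, −78 °C; BrCH2COBr, −78 → 0 °C
Reagents that add atoms: bromoacetyl bromide, BrCC(Br)=O
Why: N-Acylation of the lithiated oxazolidinone by the acyl bromide; the auxiliary stereocentre is not involved.

Step 6
Reactants: 11 phenolic tetrahydrofuran; 14 bromoacetyl imide
Product: 15 aryloxyacetyl imide
Conditions: K2CO3, acetone, 23 → 45 °C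
Reagents that add atoms: none
Why: Williamson etherification: under carbonate only the ring B phenol is deprotonated and displaces the activated α-bromide, the primary alcohol staying free.

Step 7
Reactants: 15 aryloxyacetyl imide; 16 4-(benzyloxy)-3-methoxybenzaldehyde
Product: 18 syn-aldol adduct (C-α S; C-β R as imide), via boron enolate 17 (not isolated)
Conditions: n-Bu2BOTf (2.3 equiv), i-Pr2NEt, CH2Cl2, −78 → 0 °C; 16, −78 → 0 °C; pH 7 buffer, MeOH (no peroxide)
Reagents that add atoms: none
Why: Evans syn-aldol reaction of a glycolate-type imide: the (Z)-boron enolate should react through a Zimmerman–Traxler chair on the face away from the benzyl group of the (R)-auxiliary, setting C-β (its final configuration) and C-α syn to it; the C3 hydroxymethyl is carried as a transient borinate and peroxide is avoided to spare the dithiane.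

Step 8
Reactants: 18 syn-aldol adduct
Product: 19 threo triol (C-α S, C-β S)
Conditions: NaBH4, THF/H2O (4:1), 0 → 23 °C
Reagents that add atoms: none
Why: Borohydride reduction of the exocyclic imide carbonyl should release C-γ as CH2OH and the recoverable auxiliary without touching the dithiane or either stereocentre.

Step 9
Reactants: 19 threo triol
Product: 20 erythro tris(4-nitrobenzoate) (C-α R, C-β S)
Conditions: PPh3, DIAD, 4-O2NC6H4CO2H (4.5 equiv each), THF, −20 → 23 °C
Reagents that add atoms: 4-nitrobenzoic acid, O=C(O)c1ccc(cc1)[N+](=O)[O-]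
Why: Mitsunobu esterification: the two primary hydroxyls are acylated and the benzylic C-α oxyphosphonium should be displaced by carboxylate with inversion, turning threo into erythro.

Step 10
Reactants: 20 tris(4-nitrobenzoate)
Product: 21 3,4-cis aryl ketone tris(4-nitrobenzoate) (ring A 2S,3R,4R)
Conditions: MeI, CaCO3, MeCN/THF/H2O, 45 °C
Reagents that add atoms: water, O
Why: Alkylative dithiane hydrolysis: S-methylation and hydrolysis of the aryl-stabilised thionium ion should release the ketone under CaCO3 buffering, with no free benzylic alcohol present and C4 left as formed.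

Step 11
Reactants: 21 cis ketone tris(4-nitrobenzoate)
Product: 22 all-trans ketone triol dibenzyl ether (ring A 2S,3R,4S)
Conditions: K2CO3, MeOH/THF, 0 → 23 °C
Reagents that add atoms: none
Why: Carbonate-catalysed methanolysis removes the three esters while reversible enolisation of the aryl ketone should epimerise C4 to the thermodynamically favoured 2,3-trans-3,4-trans ring; the phenols are still benzylated, so the ketone stays acidifying.

Step 12
Reactants: 22 ketone triol dibenzyl ether
Product: 23 target CNP0236429.1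
Conditions: H2 (1 atm), Pd/C (10 wt% palladium on carbon), EtOAc/MeOH, 23 °C
Reagents that add atoms: none
Why: Hydrogenolysis of the two aryl benzyl ethers under neutral conditions, stopped after two equivalents of hydrogen so that the benzylic C–O bonds and the aryl ketone are kept.

**Compound list**

1 | 4-(benzyloxy)-3,5-dimethoxybenzaldehyde | COc1cc(C=O)cc(OC)c1OCc1ccccc1 | starting material
2 | 2-[4-(benzyloxy)-3,5-dimethoxyphenyl]-1,3-dithiane | COc1cc(C2SCCCS2)cc(OC)c1OCc1ccccc1 | intermediate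
3 | syringaldehyde (4-hydroxy-3,5-dimethoxybenzaldehyde) | COc1cc(C=O)cc(OC)c1O | starting material
4 | 4-formyl-2,6-dimethoxyphenyl pivalate | COc1cc(C=O)cc(OC)c1OC(=O)C(C)(C)C | intermediate
5 | (5R)-5-[(1R,2S,5R)-menthyloxy]furan-2(5H)-one | C[C@@H]1CC[C@H]([C@@H](C1)O[C@@H]2OC(=O)C=C2)C(C)C | starting material
6 | 2-lithio derivative of dithiane 2 (in situ) | COc1cc(C2([Li])SCCCS2)cc(OC)c1OCc1ccccc1 | intermediate
7 | lithium enolate of the (4R,5R)-4-(2-aryl-1,3-dithian-2-yl)-5-menthyloxy lactone (in situ) | C[C@@H]1CC[C@H]([C@@H](C1)O[C@@H]2OC(O[Li])=C[C@H]2C3(c4cc(OC)c(OCc5ccccc5)c(OC)c4)SCCCS3)C(C)C | intermediate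
8 | (3S,4R,5R)-4-{2-[4-(benzyloxy)-3,5-dimethoxyphenyl]-1,3-dithian-2-yl}-3-{hydroxy[3,5-dimethoxy-4-(pivaloyloxy)phenyl]methyl}-5-[(1R,2S,5R)-menthyloxy]dihydrofuran-2(3H)-one, carbinol epimers | C[C@@H]1CC[C@H]([C@@H](C1)O[C@@H]2OC(=O)[C@H](C(O)c3cc(OC)c(OC(=O)C(C)(C)C)c(OC)c3)[C@H]2C4(c5cc(OC)c(OCc6ccccc6)c(OC)c5)SCCCS4)C(C)C | intermediate
9 | (2R,3R)-3-{2-[4-(benzyloxy)-3,5-dimethoxyphenyl]-1,3-dithian-2-yl}-2-[hydroxy(4-hydroxy-3,5-dimethoxyphenyl)methyl]butane-1,4-diol, carbinol epimers (in situ) | COc1cc(C(O)[C@@H](CO)[C@H](CO)C2(c3cc(OC)c(OCc4ccccc4)c(OC)c3)SCCCS2)cc(OC)c1O | intermediate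
10 | p-quinone methide of 9: 2,6-dimethoxy-4-alkylidenecyclohexa-2,5-dien-1-one carrying the two CH2OH-bearing stereocentres unchanged (in situ) | COC1=CC(=C[C@@H](CO)[C@H](CO)C2(c3cc(OC)c(OCc4ccccc4)c(OC)c3)SCCCS2)C=C(OC)C1=O | intermediate
11 | 4-[(2S,3R,4R)-4-{2-[4-(benzyloxy)-3,5-dimethoxyphenyl]-1,3-dithian-2-yl}-3-(hydroxymethyl)oxolan-2-yl]-2,6-dimethoxyphenol | COc1cc([C@H]2OC[C@H](C3(c4cc(OC)c(OCc5ccccc5)c(OC)c4)SCCCS3)[C@@H]2CO)cc(OC)c1O | intermediate
12 | (R)-4-benzyl-1,3-oxazolidin-2-one | O=C1N[C@H](Cc2ccccc2)CO1 | starting material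
13 | N-lithio derivative of 12 (in situ) | [Li]N1[C@H](Cc2ccccc2)COC1=O | intermediate
14 | (R)-4-benzyl-3-(bromoacetyl)-1,3-oxazolidin-2-one | O=C(CBr)N1[C@H](Cc2ccccc2)COC1=O | intermediate
15 | (R)-4-benzyl-3-(aryloxyacetyl)oxazolidin-2-one, aryl = ring B of 11 (ring A 2S,3R,4R) | COc1cc([C@H]2OC[C@H](C3(c4cc(OC)c(OCc5ccccc5)c(OC)c4)SCCCS3)[C@@H]2CO)cc(OC)c1OCC(=O)N1[C@H](Cc2ccccc2)COC1=O | intermediate
16 | 4-(benzyloxy)-3-methoxybenzaldehyde | COc1cc(C=O)ccc1OCc1ccccc1 | starting material
17 | di-n-butylboron (Z)-enolate of 15 with the C3 hydroxymethyl as its di-n-butylborinate (in situ) | COc1cc([C@H]2OC[C@H](C3(c4cc(OC)c(OCc5ccccc5)c(OC)c4)SCCCS3)[C@@H]2COB(CCCC)CCCC)cc(OC)c1O/C=C(\OB(CCCC)CCCC)N1[C@H](Cc2ccccc2)COC1=O | intermediate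
18 | (4R)-4-benzyl-3-[(2R,3S)-2-aryloxy-3-[4-(benzyloxy)-3-methoxyphenyl]-3-hydroxypropanoyl]oxazolidin-2-one, syn-aldol adduct | COc1cc([C@H](O)[C@H](C(=O)N2[C@H](Cc3ccccc3)COC2=O)Oc2c(OC)cc([C@H]3OC[C@H](C4(c5cc(OC)c(OCc6ccccc6)c(OC)c5)SCCCS4)[C@@H]3CO)cc2OC)ccc1OCc1ccccc1 | intermediate
19 | threo triol: (1S,2S)-2-aryloxy-1-[4-(benzyloxy)-3-methoxyphenyl]propane-1,3-diol on the dithiane-bearing ring A (2S,3R,4R) | COc1cc([C@H](O)[C@H](CO)Oc2c(OC)cc([C@H]3OC[C@H](C4(c5cc(OC)c(OCc6ccccc6)c(OC)c5)SCCCS4)[C@@H]3CO)cc2OC)ccc1OCc1ccccc1 | intermediate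
20 | erythro tris(4-nitrobenzoate) (C-α R, C-β S; esters on C-α–O, C-γ–O and the C3 CH2O) | COc1cc([C@@H](OC(=O)c2ccc(cc2)[N+](=O)[O-])[C@H](COC(=O)c2ccc(cc2)[N+](=O)[O-])Oc2c(OC)cc([C@H]3OC[C@H](C4(c5cc(OC)c(OCc6ccccc6)c(OC)c5)SCCCS4)[C@@H]3COC(=O)c3ccc(cc3)[N+](=O)[O-])cc2OC)ccc1OCc1ccccc1 | intermediate
21 | 3,4-cis aryl ketone tris(4-nitrobenzoate), ring A (2S,3R,4R) | COc1cc([C@@H](OC(=O)c2ccc(cc2)[N+](=O)[O-])[C@H](COC(=O)c2ccc(cc2)[N+](=O)[O-])Oc2c(OC)cc([C@H]3OC[C@H](C(=O)c4cc(OC)c(OCc5ccccc5)c(OC)c4)[C@@H]3COC(=O)c3ccc(cc3)[N+](=O)[O-])cc2OC)ccc1OCc1ccccc1 | intermediate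
22 | all-trans ketone triol, both phenols as benzyl ethers, ring A (2S,3R,4S), side chain (C-α R, C-β S) | COc1cc([C@@H](O)[C@H](CO)Oc2c(OC)cc([C@H]3OC[C@@H](C(=O)c4cc(OC)c(OCc5ccccc5)c(OC)c4)[C@@H]3CO)cc2OC)ccc1OCc1ccccc1 | intermediate
23 | CNP0236429.1 | COc1cc([C@@H](O)[C@H](CO)Oc2c(OC)cc([C@H]3OC[C@@H](C(=O)c4cc(OC)c(O)c(OC)c4)[C@@H]3CO)cc2OC)ccc1O | target

**Step count**

Total steps: 12. Longest linear sequence: 10 steps (1, 3, 4, 6, 7, 8, 9, 10, 11, 12).

**Steps most likely to fail**

1. Step 9. The electron-rich benzylic oxyphosphonium ion may ionise before the carboxylate attacks, so that substitution runs with partial retention, or it may eliminate towards the aryl enol ether. The fallback sets out from 19 and replaces substitution by an oxidation–reduction pair. Activated MnO2 (CH2Cl2, 23 °C) should oxidise only the benzylic C-α hydroxyl to the α-aryloxy ketone F1. Zn(BH4)2 (Et2O/THF, −20 °C) should reduce it under chelation control (Cram chelate between the carbonyl and the C-β aryloxy oxygen, hydride from the side of the C-β hydrogen) to the erythro triol F2. MeI/CaCO3 hydrolysis of the dithiane should give the cis ketone triol F3, and K2CO3 in MeOH should epimerise C4, which comes back to the route at 22.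

2. Step 7. The free C3 hydroxymethyl and the thioacetal sulfurs may sequester the boron triflate, leaving enolisation incomplete and letting an unselective background aldol reaction run. The fallback sets out from 15 and replaces the transient borinate by covalent protection. TBSCl/imidazole (DMF) should give the silyl ether F4, and the same boron aldol reaction with 16 (1.1 equiv n-Bu2BOTf) should give the silylated syn-aldol adduct F5. HF·pyridine (THF, 0 °C) then comes back to the route at 18.

3. Step 4. Irreversible Friedel–Crafts capture of the benzylic electrophile by the electron-rich ring C (aryltetralin formation) may compete with the reversible O-capture, or a quinone methide formed during the hydride stage may be reduced. The fallback sets out from aldehyde 4 and enolate 7 and generates the same quinone methide oxidatively from a C–H precursor, without acid. NaBH4 (MeOH, 0 °C) should reduce 4 to the benzylic alcohol F6 and PBr3 (Et2O, 0 °C) should give the benzylic bromide F7. Enolate 7 is alkylated with F7 (THF/DMPU, −78 → −40 °C) anti to the C4 substituent to give the benzylated lactone F8. LiAlH4 should give the phenolic diol F9, which has no benzylic oxygen to ionise. Ag2O in CH2Cl2 should then oxidise the 4-alkyl-2,6-dimethoxyphenol to quinone methide 10, which closes as in step 4 and comes back to the route at 11.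

**Further compounds**

F1 | step 9 | α-aryloxy ketone: (2S)-2-aryloxy-1-[4-(benzyloxy)-3-methoxyphenyl]-3-hydroxypropan-1-one on the dithiane-bearing ring A | COc1cc(C(=O)[C@H](CO)Oc2c(OC)cc([C@H]3OC[C@H](C4(c5cc(OC)c(OCc6ccccc6)c(OC)c5)SCCCS4)[C@@H]3CO)cc2OC)ccc1OCc1ccccc1
F2 | step 9 | erythro triol (C-α R, C-β S) with the dithiane in place | COc1cc([C@@H](O)[C@H](CO)Oc2c(OC)cc([C@H]3OC[C@H](C4(c5cc(OC)c(OCc6ccccc6)c(OC)c5)SCCCS4)[C@@H]3CO)cc2OC)ccc1OCc1ccccc1
F3 | step 9 | 3,4-cis ketone erythro triol dibenzyl ether, ring A (2S,3R,4R) | COc1cc([C@@H](O)[C@H](CO)Oc2c(OC)cc([C@H]3OC[C@H](C(=O)c4cc(OC)c(OCc5ccccc5)c(OC)c4)[C@@H]3CO)cc2OC)ccc1OCc1ccccc1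
F4 | step 7 | tert-butyldimethylsilyl ether of 15 at the C3 hydroxymethyl | COc1cc([C@H]2OC[C@H](C3(c4cc(OC)c(OCc5ccccc5)c(OC)c4)SCCCS3)[C@@H]2CO[Si](C)(C)C(C)(C)C)cc(OC)c1OCC(=O)N1[C@H](Cc2ccccc2)COC1=O
F5 | step 7 | tert-butyldimethylsilyl ether of syn-aldol adduct 18 at the C3 hydroxymethyl | COc1cc([C@H](O)[C@H](C(=O)N2[C@H](Cc3ccccc3)COC2=O)Oc2c(OC)cc([C@H]3OC[C@H](C4(c5cc(OC)c(OCc6ccccc6)c(OC)c5)SCCCS4)[C@@H]3CO[Si](C)(C)C(C)(C)C)cc2OC)ccc1OCc1ccccc1
F6 | step 4 | 4-(hydroxymethyl)-2,6-dimethoxyphenyl pivalate | COc1cc(CO)cc(OC)c1OC(=O)C(C)(C)C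
F7 | step 4 | 4-(bromomethyl)-2,6-dimethoxyphenyl pivalate | COc1cc(CBr)cc(OC)c1OC(=O)C(C)(C)C
F8 | step 4 | (3R,4R,5R)-3-[3,5-dimethoxy-4-(pivaloyloxy)benzyl]-4-{2-[4-(benzyloxy)-3,5-dimethoxyphenyl]-1,3-dithian-2-yl}-5-[(1R,2S,5R)-menthyloxy]dihydrofuran-2(3H)-one | C[C@@H]1CC[C@H]([C@@H](C1)O[C@@H]2OC(=O)[C@H](Cc3cc(OC)c(OC(=O)C(C)(C)C)c(OC)c3)[C@H]2C4(c5cc(OC)c(OCc6ccccc6)c(OC)c5)SCCCS4)C(C)C
F9 | step 4 | (2R,3R)-3-{2-[4-(benzyloxy)-3,5-dimethoxyphenyl]-1,3-dithian-2-yl}-2-(4-hydroxy-3,5-dimethoxybenzyl)butane-1,4-diol | COc1cc(C[C@@H](CO)[C@H](CO)C2(c3cc(OC)c(OCc4ccccc4)c(OC)c3)SCCCS2)cc(OC)c1O
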